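**Plan**
- Ring numbering: C1 carries the CH2OAc carbon, C2 is the olefinic CH, C3 the ketone, C4 the farnesylated oxirane carbon, C5 the oxirane CH, C6 the carbinol. The array C6(OH)–C1(=C2)–CH2O is what an α,β-unsaturated ester leaves when its α-carbon C1 adds to a C6 aldehyde. The cis-oxirane C4–C5 of the 7-oxabicyclo[4.1.0]heptenone is the epoxide of a Z-allylic alcohol.
- Retrosynthetic cuts, in order: C1–C6 (intramolecular Morita–Baylis–Hillman), C2–C3 (propiolate acetylide plus C3 aldehyde), C4=C5 (Still–Gennari olefination), C4–farnesyl (phosphonate alkylation).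
- Forward: the C3–C6 chain is built linearly and epoxidised, C1/C2 are added as propiolate, and the only carbocycle closes in step 11. Ester reduction, acetylation and C3 oxidation follow.
- Stereochemistry: C4 and C5 come from the Sharpless epoxidation with L-(+)-DET. A temporary C3 carbinol (chelation-controlled alkynylation) steers the C6 carbinol in the ring closure and is then oxidised to the ketone.

Key step: step 11

Remark: "farnesyl" means (2E,6E)-3,7,11-trimethyldodeca-2,6,10-trien-1-yl. Locants C1–C6 in the names of cyclic compounds follow the ring numbering above, and in the Why lines these same locants are used for the corresponding atoms of the acyclic intermediates.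

**Step 1**
Reactants: 1 (2E,6E)-farnesyl bromide; 2 methyl 2-[bis(2,2,2-trifluoroethoxy)phosphoryl]acetate
Product: 4 methyl 2-[bis(2,2,2-trifluoroethoxy)phosphoryl]-2-farnesylacetate (racemic), via sodium phosphonate anion 3 (not isolated)
Conditions: 2 (1.3 equiv), NaH, THF/DMF, 0 °C; then 1, 0 °C to rt
Reagents that add atoms: none
Why: SN2 alkylation of the stabilised phosphonoacetate carbanion by the primary allylic bromide, with excess phosphonate to suppress dialkylation; the new centre is lost in step 2.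

**Step 2**
Reactants: 4 farnesylated phosphonate; 5 2-[(4-methoxybenzyl)oxy]acetaldehyde
Product: 7 methyl (2Z)-2-farnesyl-4-[(4-methoxybenzyl)oxy]but-2-enoate, via potassium phosphonate anion 6 (not isolated)
Conditions: KN(SiMe3)2, 18-crown-6, THF, −78 °C; then 5
Reagents that add atoms: none
Why: Still–Gennari olefination; the trifluoroethyl phosphonate with a dissociated potassium counter-ion collapses from the kinetic adduct and places the ester cis to the CH2OPMB arm (Z), the geometry the cis-oxirane needs.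

**Step 3**
Reactants: 7 (Z)-enoate
Product: 8 (2Z)-2-farnesyl-4-[(4-methoxybenzyl)oxy]but-2-en-1-ol
Conditions: iBu2AlH (2.3 equiv), CH2Cl2, −78 °C; aq. KNaC4H4O6 work-up
Reagents that add atoms: none
Why: 1,2-reduction of the conjugated ester by iBu2AlH at low temperature gives the allylic alcohol and leaves the olefin geometry and the PMB ether unchanged.

**Step 4**
Reactants: 8 (Z)-allylic alcohol
Product: 9 [(2S,3R)-2-farnesyl-3-{[(4-methoxybenzyl)oxy]methyl}oxiran-2-yl]methanol
Conditions: Ti(OiPr)4 (20 mol %), L-(+)-diethyl tartrate (24 mol %), t-BuOOH (anhydrous), 4 Å molecular sieves, CH2Cl2, −20 °C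
Reagents that add atoms: tert-butyl hydroperoxide, CC(C)(C)OO
Why: Sharpless asymmetric epoxidation; the titanium tartrate complex oxidises only the olefin with an allylic hydroxyl (the nearest farnesyl olefin is bis-homoallylic), L-(+)-DET should deliver oxygen to the face giving the (2S,3R) epoxy alcohol as for other (Z)-2-alken-1-ols, and the Z geometry becomes the cis-oxirane (C4 and C5).

**Step 5**
Reactants: 9 epoxy alcohol
Product: 10 (2R,3R)-2-farnesyl-3-{[(4-methoxybenzyl)oxy]methyl}oxirane-2-carbaldehyde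
Conditions: Dess–Martin periodinane, pyridine, CH2Cl2, 0 °C to rt
Reagents that add atoms: none
Why: Dess–Martin oxidation of the primary alcohol under buffered conditions; the aldehyde has a quaternary α-carbon and cannot epimerise, and the oxirane and olefins are inert.

**Step 6**
Reactants: 10 epoxy aldehyde; 11 methyl propiolate
Product: 14 methyl (4R)-4-hydroxy-4-[(2S,3R)-2-farnesyl-3-{[(4-methoxybenzyl)oxy]methyl}oxiran-2-yl]but-2-ynoate, via lithium acetylide 12 (not isolated), via bromozinc acetylide 13 (not isolated)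
Conditions: 11, LiN(SiMe3)2, THF, −78 °C; ZnBr2, −78 °C; then 10, THF/Et2O, −78 to 0 °C; pH 7 buffer
Reagents that add atoms: none
Why: Chelation-controlled (Cram chelate) addition of an alkynylzinc halide to an α-oxygenated aldehyde: zinc bridging the formyl and oxirane oxygens holds the carbonyl syn to the C–O bond, and attack from the farnesyl side, away from the cis CH2OPMB arm on C5, should give the (4R) carbinol whose oxygen will lie anti to the oxirane oxygen in the later ring.

**Step 7**
Reactants: 14 propargylic alcohol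
Product: 15 methyl (4R)-4-[(2R,3R)-2-farnesyl-3-{[(4-methoxybenzyl)oxy]methyl}oxiran-2-yl]-4-(triethylsilyloxy)but-2-ynoate
Conditions: Et3SiOTf, 2,6-lutidine, CH2Cl2, −78 °C
Reagents that add atoms: triethylsilyl trifluoromethanesulfonate, CC[Si](CC)(CC)OS(=O)(=O)C(F)(F)F
Why: Silyl triflate silylation of the hindered secondary alcohol; the ether prevents butenolide formation after the semi-reduction and is the more labile of the two silyl groups used later.

**Step 8**
Reactants: 15 silyloxy ynoate
Product: 16 methyl (2Z,4R)-4-[(2R,3R)-2-farnesyl-3-{[(4-methoxybenzyl)oxy]methyl}oxiran-2-yl]-4-(triethylsilyloxy)but-2-enoate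
Conditions: H2 (1 atm), Pd/CaCO3 poisoned with Pb(OAc)2, quinoline, EtOAc, rt
Reagents that add atoms: none
Why: Lindlar semi-hydrogenation; syn delivery of hydrogen on the poisoned palladium surface gives the (Z)-enoate and stops there, and the trisubstituted olefins, PMB ether and oxirane are inert.

**Step 9**
Reactants: 16 PMB ether
Product: 17 methyl (2Z,4R)-4-[(2R,3R)-2-farnesyl-3-(hydroxymethyl)oxiran-2-yl]-4-(triethylsilyloxy)but-2-enoate
Conditions: DDQ, CH2Cl2/pH 7 phosphate buffer, 0 °C
Reagents that add atoms: none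
Why: Oxidative PMB cleavage by DDQ through the benzylic oxocarbenium ion and its hemiacetal; the buffered two-phase medium should spare the silyl ether, the oxirane and the electron-poor enoate.

**Step 10**
Reactants: 17 primary alcohol
Product: 18 methyl (2Z,4R)-4-[(2R,3S)-2-farnesyl-3-formyloxiran-2-yl]-4-(triethylsilyloxy)but-2-enoate
Conditions: Dess–Martin periodinane, pyridine, CH2Cl2, 0 °C; used without storage
Reagents that add atoms: none
Why: Dess–Martin oxidation of the primary epoxy alcohol gives an aldehyde that cannot enolise, because its α-carbon C5 is an oxirane carbon.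

**Step 11**
Reactants: 18 epoxy aldehyde (Z)-enoate
Product: 21 methyl (3R,4R,5R,6R)-4,5-epoxy-4-farnesyl-6-hydroxy-3-(triethylsilyloxy)cyclohex-1-ene-1-carboxylate, via phosphonium enolate 19 (not isolated), via phosphonium aldolate 20 (not isolated)
Conditions: PMe3 (0.3 equiv, 1 M in toluene), CH2Cl2, 0 °C to rt
Reagents that add atoms: none
Why: PMe3 adds reversibly to C2 of the enoate to give the β-phosphonium ester enolate 19, whose α-carbon C1 attacks the oxiranyl aldehyde carbon C6 in a 6-(enolexo)-exo-trig aldol to give aldolate 20; proton transfer from C1 and E1cB loss of PMe3 then restore the C1=C2 bond inside the new cyclohexene. The closest known reaction is the trialkylphosphine-mediated intramolecular Morita–Baylis–Hillman cyclisation of enoates and enones whose formyl group is tethered through the β-carbon. Because C2 is sp3 in 19, the Z geometry of 18 is immaterial and the ring olefin is necessarily cis. The step needs only the six-membered closure, which is the single ring size open to the C1 enolate, and facial selectivity at C6. C6 should be controlled by the half-chair in which C1 reaches C6 anti to the C5–O oxirane bond while the pseudo-axial C3 silyloxy group keeps the phosphonium on the opposite, oxirane-side face of C2, so that the developing alkoxide lies next to P+ and ends syn to the oxirane oxygen and trans to the C3 silyl ether. The neutral aprotic conditions should leave the oxirane, the silyl ether and the triene untouched.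

**Step 12**
Reactants: 21 cyclohexenol ester
Product: 22 methyl (3R,4R,5R,6R)-6-(tert-butyldimethylsilyloxy)-4,5-epoxy-4-farnesyl-3-(triethylsilyloxy)cyclohex-1-ene-1-carboxylate
Conditions: t-BuMe2SiOTf, 2,6-lutidine, CH2Cl2, −78 to 0 °C
Reagents that add atoms: tert-butyldimethylsilyl trifluoromethanesulfonate, CC(C)(C)[Si](C)(C)OS(=O)(=O)C(F)(F)F
Why: Silyl triflate silylation of the secondary allylic alcohol; TBS is chosen so that the C3 TES ether can later be removed in its presence.

**Step 13**
Reactants: 22 bis-silyl ether ester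
Product: 23 [(3R,4R,5R,6R)-6-(tert-butyldimethylsilyloxy)-4,5-epoxy-4-farnesyl-3-(triethylsilyloxy)cyclohex-1-en-1-yl]methanol
Conditions: iBu2AlH (2.5 equiv), CH2Cl2, −78 °C; aq. KNaC4H4O6 work-up
Reagents that add atoms: none
Why: iBu2AlH 1,2-reduction of the conjugated methyl ester to the primary allylic alcohol at −78 °C, a temperature at which silyl ethers and the oxirane are not attacked.

**Step 14**
Reactants: 23 primary allylic alcohol
Product: 24 [(3R,4R,5R,6R)-6-(tert-butyldimethylsilyloxy)-4,5-epoxy-4-farnesyl-3-(triethylsilyloxy)cyclohex-1-en-1-yl]methyl acetate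
Conditions: Ac2O, pyridine, DMAP (cat.), CH2Cl2, 0 °C
Reagents that add atoms: acetic anhydride, CC(=O)OC(C)=O
Why: DMAP-catalysed acetylation of the only free hydroxyl group.

**Step 15**
Reactants: 24 acetate
Product: 25 [(3R,4S,5R,6R)-6-(tert-butyldimethylsilyloxy)-4,5-epoxy-4-farnesyl-3-hydroxycyclohex-1-en-1-yl]methyl acetate
Conditions: PPTS (cat.), MeOH/CH2Cl2, 0 °C to rt
Reagents that add atoms: none
Why: Acid-catalysed methanolysis cleaves the TES ether much faster than the bulkier TBS ether (selective silyl ether cleavage) and is too mild to open the oxirane or transesterify the acetate; the C4 descriptor changes only through CIP priorities.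

**Step 16**
Reactants: 25 C3 alcohol
Product: 26 [(4R,5R,6R)-6-(tert-butyldimethylsilyloxy)-4,5-epoxy-4-farnesyl-3-oxocyclohex-1-en-1-yl]methyl acetate
Conditions: Dess–Martin periodinane, pyridine, CH2Cl2, 0 °C to rt
Reagents that add atoms: none
Why: Dess–Martin oxidation of the secondary allylic alcohol to the enone removes the auxiliary C3 stereocentre.

**Step 17**
Reactants: 26 silyl-protected enone
Product: 27 [(4R,5R,6R)-4,5-epoxy-4-farnesyl-6-hydroxy-3-oxocyclohex-1-en-1-yl]methyl acetate (CNP0184985.1)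
Conditions: HF·pyridine, pyridine, THF, 0 °C to rt
Reagents that add atoms: none
Why: Buffered HF·pyridine cleaves the remaining silyl ether without base, which should avoid acetyl migration and elimination at the γ-oxygenated enone and leaves C4, C5 and C6 untouched.

**Compound list**
1 | (2E,6E)-farnesyl bromide | CC(C)=CCC/C(C)=C/CC/C(C)=C/CBr | starting material
2 | methyl 2-[bis(2,2,2-trifluoroethoxy)phosphoryl]acetate | COC(=O)CP(=O)(OCC(F)(F)F)OCC(F)(F)F | starting material
3 | sodium salt of 2 (phosphonate carbanion) | [Na+].COC(=O)[CH-]P(=O)(OCC(F)(F)F)OCC(F)(F)F | intermediate (not isolated)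
4 | methyl 2-[bis(2,2,2-trifluoroethoxy)phosphoryl]-2-farnesylacetate, racemic | COC(=O)C(C/C=C(\C)CC/C=C(\C)CCC=C(C)C)P(=O)(OCC(F)(F)F)OCC(F)(F)F | intermediate
5 | 2-[(4-methoxybenzyl)oxy]acetaldehyde | O=CCOCc1ccc(OC)cc1 | starting material
6 | potassium salt of 4 (phosphonate carbanion) | [K+].COC(=O)[C-](C/C=C(\C)CC/C=C(\C)CCC=C(C)C)P(=O)(OCC(F)(F)F)OCC(F)(F)F | intermediate (not isolated)
7 | methyl (2Z)-2-farnesyl-4-[(4-methoxybenzyl)oxy]but-2-enoate | COC(=O)/C(C/C=C(\C)CC/C=C(\C)CCC=C(C)C)=C\COCc1ccc(OC)cc1 | intermediate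
8 | (2Z)-2-farnesyl-4-[(4-methoxybenzyl)oxy]but-2-en-1-ol | OC/C(C/C=C(\C)CC/C=C(\C)CCC=C(C)C)=C\COCc1ccc(OC)cc1 | intermediate
9 | [(2S,3R)-2-farnesyl-3-{[(4-methoxybenzyl)oxy]methyl}oxiran-2-yl]methanol | OC[C@]1(C/C=C(\C)CC/C=C(\C)CCC=C(C)C)O[C@@H]1COCc1ccc(OC)cc1 | intermediate
10 | (2R,3R)-2-farnesyl-3-{[(4-methoxybenzyl)oxy]methyl}oxirane-2-carbaldehyde | O=C[C@]1(C/C=C(\C)CC/C=C(\C)CCC=C(C)C)O[C@@H]1COCc1ccc(OC)cc1 | intermediate
11 | methyl propiolate | C#CC(=O)OC | starting material
12 | lithium acetylide of methyl propiolate | [Li]C#CC(=O)OC | intermediate (not isolated)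
13 | bromozinc acetylide of methyl propiolate | Br[Zn]C#CC(=O)OC | intermediate (not isolated)
14 | methyl (4R)-4-hydroxy-4-[(2S,3R)-2-farnesyl-3-{[(4-methoxybenzyl)oxy]methyl}oxiran-2-yl]but-2-ynoate | COC(=O)C#C[C@@H](O)[C@]1(C/C=C(\C)CC/C=C(\C)CCC=C(C)C)O[C@@H]1COCc1ccc(OC)cc1 | intermediate
15 | methyl (4R)-4-[(2R,3R)-2-farnesyl-3-{[(4-methoxybenzyl)oxy]methyl}oxiran-2-yl]-4-(triethylsilyloxy)but-2-ynoate | COC(=O)C#C[C@@H](O[Si](CC)(CC)CC)[C@]1(C/C=C(\C)CC/C=C(\C)CCC=C(C)C)O[C@@H]1COCc1ccc(OC)cc1 | intermediate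
16 | methyl (2Z,4R)-4-[(2R,3R)-2-farnesyl-3-{[(4-methoxybenzyl)oxy]methyl}oxiran-2-yl]-4-(triethylsilyloxy)but-2-enoate | COC(=O)/C=C\[C@@H](O[Si](CC)(CC)CC)[C@]1(C/C=C(\C)CC/C=C(\C)CCC=C(C)C)O[C@@H]1COCc1ccc(OC)cc1 | intermediate
17 | methyl (2Z,4R)-4-[(2R,3R)-2-farnesyl-3-(hydroxymethyl)oxiran-2-yl]-4-(triethylsilyloxy)but-2-enoate | COC(=O)/C=C\[C@@H](O[Si](CC)(CC)CC)[C@]1(C/C=C(\C)CC/C=C(\C)CCC=C(C)C)O[C@@H]1CO | intermediate
18 | methyl (2Z,4R)-4-[(2R,3S)-2-farnesyl-3-formyloxiran-2-yl]-4-(triethylsilyloxy)but-2-enoate | COC(=O)/C=C\[C@@H](O[Si](CC)(CC)CC)[C@]1(C/C=C(\C)CC/C=C(\C)CCC=C(C)C)O[C@@H]1C=O | intermediate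
19 | β-trimethylphosphonium ester enolate from 18 (C2 configuration and enolate geometry undefined) | COC([O-])=CC([P+](C)(C)C)[C@@H](O[Si](CC)(CC)CC)[C@]1(C/C=C(\C)CC/C=C(\C)CCC=C(C)C)O[C@@H]1C=O | intermediate (not isolated)
20 | cyclised trimethylphosphonium aldolate (C1 and C2 configurations undefined) | COC(=O)C1C([P+](C)(C)C)[C@@H](O[Si](CC)(CC)CC)[C@]2(C/C=C(\C)CC/C=C(\C)CCC=C(C)C)O[C@@H]2[C@@H]1[O-] | intermediate (not isolated)
21 | methyl (3R,4R,5R,6R)-4,5-epoxy-4-farnesyl-6-hydroxy-3-(triethylsilyloxy)cyclohex-1-ene-1-carboxylate | COC(=O)C1=C[C@@H](O[Si](CC)(CC)CC)[C@]2(C/C=C(\C)CC/C=C(\C)CCC=C(C)C)O[C@@H]2[C@@H]1O | intermediate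
22 | methyl (3R,4R,5R,6R)-6-(tert-butyldimethylsilyloxy)-4,5-epoxy-4-farnesyl-3-(triethylsilyloxy)cyclohex-1-ene-1-carboxylate | COC(=O)C1=C[C@@H](O[Si](CC)(CC)CC)[C@]2(C/C=C(\C)CC/C=C(\C)CCC=C(C)C)O[C@@H]2[C@@H]1O[Si](C)(C)C(C)(C)C | intermediate
23 | [(3R,4R,5R,6R)-6-(tert-butyldimethylsilyloxy)-4,5-epoxy-4-farnesyl-3-(triethylsilyloxy)cyclohex-1-en-1-yl]methanol | OCC1=C[C@@H](O[Si](CC)(CC)CC)[C@]2(C/C=C(\C)CC/C=C(\C)CCC=C(C)C)O[C@@H]2[C@@H]1O[Si](C)(C)C(C)(C)C | intermediate
24 | [(3R,4R,5R,6R)-6-(tert-butyldimethylsilyloxy)-4,5-epoxy-4-farnesyl-3-(triethylsilyloxy)cyclohex-1-en-1-yl]methyl acetate | CC(=O)OCC1=C[C@@H](O[Si](CC)(CC)CC)[C@]2(C/C=C(\C)CC/C=C(\C)CCC=C(C)C)O[C@@H]2[C@@H]1O[Si](C)(C)C(C)(C)C | intermediate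
25 | [(3R,4S,5R,6R)-6-(tert-butyldimethylsilyloxy)-4,5-epoxy-4-farnesyl-3-hydroxycyclohex-1-en-1-yl]methyl acetate | CC(=O)OCC1=C[C@@H](O)[C@]2(C/C=C(\C)CC/C=C(\C)CCC=C(C)C)O[C@@H]2[C@@H]1O[Si](C)(C)C(C)(C)C | intermediate
26 | [(4R,5R,6R)-6-(tert-butyldimethylsilyloxy)-4,5-epoxy-4-farnesyl-3-oxocyclohex-1-en-1-yl]methyl acetate | CC(=O)OCC1=CC(=O)[C@]2(C/C=C(\C)CC/C=C(\C)CCC=C(C)C)O[C@@H]2[C@@H]1O[Si](C)(C)C(C)(C)C | intermediate
27 | [(4R,5R,6R)-4,5-epoxy-4-farnesyl-6-hydroxy-3-oxocyclohex-1-en-1-yl]methyl acetate (CNP0184985.1) | CC(=O)OCC1=CC(=O)[C@]2(C/C=C(\C)CC/C=C(\C)CCC=C(C)C)O[C@@H]2[C@@H]1O | target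

**Step count and risks**
Total steps: 17. Longest linear sequence: 17 steps (from 1 and 2).

Steps most likely to fail:

1. Step 11. Facial selectivity in the aldol stage may run the other way: the dipole-minimised arrangement, with the formyl oxygen turned away from the oxirane oxygen, could override the phosphonium–alkoxide contact, so that the carbinol forms anti to the oxirane. Slow turnover of the oxo ester is a second concern. The fallback sets out from 18 and returns at 21. The cyclisation is still run, the resulting C6-epimeric cyclohexenol F1 is oxidised with Dess–Martin periodinane/pyridine to the cyclic β-keto ester F2, and this is reduced with NaBH4/CeCl3·7H2O in MeOH at −78 °C (Luche 1,2-reduction, hydride expected anti to the oxirane oxygen) to give 21. C6 is then set by a carbonyl reduction and no longer by the ring closure.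

2. Step 6. Chelation may be incomplete, so that open-chain (Felkin–Anh-type) addition dominates and the carbinol centre forms mainly with the opposite configuration. The fallback sets out from 10 and returns at 14. The addition is run with the lithium acetylide alone, the epimer mixture containing the (4S)-propargylic alcohol F3 is oxidised with Dess–Martin periodinane to the ynone F4, and this is reduced with (S)-2-methyl-CBS-oxazaborolidine and catecholborane in toluene at −78 °C (Corey–Bakshi–Shibata reduction, alkynyl group as the small substituent) to give 14 under reagent control.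

3. Step 4. Turnover may be slow and enantiofacial discrimination incomplete, as is typical of Z-configured allylic alcohols in the titanium tartrate epoxidation. The fallback sets out from 9 of insufficient enantiomeric purity and returns at 9. Esterification with (S)-O-methylmandelic acid (DCC, DMAP, CH2Cl2) gives the mandelate ester F5 together with its minor diastereomer, which is removed by chromatography; methanolysis (K2CO3, MeOH, 0 °C) then regenerates 9. Enantiomeric purity then rests on a separation of diastereomers and not on the catalyst.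

**Further compounds**
F1 | step 11 | methyl (3R,4R,5R,6S)-4,5-epoxy-4-farnesyl-6-hydroxy-3-(triethylsilyloxy)cyclohex-1-ene-1-carboxylate | COC(=O)C1=C[C@@H](O[Si](CC)(CC)CC)[C@]2(C/C=C(\C)CC/C=C(\C)CCC=C(C)C)O[C@@H]2[C@H]1O
F2 | step 11 | methyl (3R,4R,5S)-4,5-epoxy-4-farnesyl-6-oxo-3-(triethylsilyloxy)cyclohex-1-ene-1-carboxylate | COC(=O)C1=C[C@@H](O[Si](CC)(CC)CC)[C@]2(C/C=C(\C)CC/C=C(\C)CCC=C(C)C)O[C@@H]2C1=O
F3 | step 6 | methyl (4S)-4-hydroxy-4-[(2S,3R)-2-farnesyl-3-{[(4-methoxybenzyl)oxy]methyl}oxiran-2-yl]but-2-ynoate | COC(=O)C#C[C@H](O)[C@]1(C/C=C(\C)CC/C=C(\C)CCC=C(C)C)O[C@@H]1COCc1ccc(OC)cc1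
F4 | step 6 | methyl 4-[(2R,3R)-2-farnesyl-3-{[(4-methoxybenzyl)oxy]methyl}oxiran-2-yl]-4-oxobut-2-ynoate | COC(=O)C#CC(=O)[C@]1(C/C=C(\C)CC/C=C(\C)CCC=C(C)C)O[C@@H]1COCc1ccc(OC)cc1
F5 | step 4 | [(2S,3R)-2-farnesyl-3-{[(4-methoxybenzyl)oxy]methyl}oxiran-2-yl]methyl (2S)-2-methoxy-2-phenylacetate | CO[C@@H](c1ccccc1)C(=O)OC[C@]1(C/C=C(\C)CC/C=C(\C)CCC=C(C)C)O[C@@H]1COCc1ccc(OC)cc1
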